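West is slow: after 50.0 min its two products hold 57.0 % of the charge, and its last reading gives an excess of 15.8 % with a scatter of 3.7 percentage points, so I want a figure that uses every reading.

in all of them: left-handed substrate 0.10 M; right-handed substrate 0.10 M

| run | partner | precatalyst | temperature | remark | time |
|---|---|---|---|---|---|
| west | 0.40 M | 30 mM | 25 °C | run made earlier |  |
| winter | 0.400 M | 15 mM | 25 °C |  | 2.5 h |
| dusk | 0.400 M | 15 mM | 0 °C |  | 2.5 h |

west run (percent of the left-handed substrate and right-handed substrate together charged)

| time / min | left-handed product / % | right-handed product / % |
|---|---|---|
| 4.00 | 8 | 4 |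
| 6.00 | 9 | 6 |
| 8.00 | 14 | 7 |
| 12.0 | 17 | 9 |
| 20.0 | 25 | 14 |
| 30.0 | 31 | 18 |
| 50.0 | 33 | 24 |

(scatter of a reading: 1.5 percentage points)

- partner is single-handed; left-handed substrate and right-handed substrate are mirror images of each other, charged as a racemate, each of them at the stated concentration
- the earlier runs do not show what temperature does; that part of a forecast is a guess
- an excess is below zero if the other one leads
- no earlier run changes the charge of precatalyst; that part of a forecast is a guess
- the handed part of partner does not stay in what it makes, so the products of the two hands are mirror images too

* the best flask by excess of left-handed product over right-handed product; "all alike" if 1.5 percentage points covers them all (winter / dusk / all alike)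
* excess of left-handed product over right-handed product at the end, winter
* excess of left-handed product over right-handed product at the end, dusk

Left-handed product sums to 137 % over the west readings and right-handed product to 82.0 %. The first sum over the second is my mean product ratio, an apparent selectivity factor, 1.67. As an excess this is 25.1 %, with a scatter of 2.6 points.

I now turn the settings by hand. Time first: in a plain resolution the excess sinks as the substrates drain. In west, the readings up to 12.0 min pool to 29.7 % and the later ones to 22.8 %. Replacing the curve by its mean therefore errs by 2.3 points against the later readings. Winter and dusk charge half the precatalyst of west, and dusk is colder; both effects are guesses, even in sign, so I leave the ratio unchanged. I put winter and dusk level at 25.1 %, with the later 22.8 % as my low side, since each runs 2.5 h, longer than west's last reading.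

The forecast differs: dusk best, winter 26 % (20 % to 31 %), dusk 33 % (26 % to 41 %), on its ground that “Lower conversion favours dusk”. The flasks give winter best, winter 21.9 % and dusk 16.9 %.

    partner + left-handed substrate → left-handed product (k = 0.0840 L mol⁻¹ min⁻¹, Ea = 60.0 kJ mol⁻¹)
    partner + right-handed substrate → right-handed product (k = 0.0468 L mol⁻¹ min⁻¹, Ea = 55.0 kJ mol⁻¹)
    left-handed substrate + racemization catalyst ⇌ right-handed substrate + racemization catalyst, rate k3*[racemization catalyst]*[left-handed substrate] forward; the back reaction follows from the equilibrium constant (k = 2.84 L mol⁻¹ min⁻¹, Ea = 53.0 kJ mol⁻¹)
    partner + precatalyst → racemization catalyst + spent reagent (k = 0.191 L mol⁻¹ min⁻¹, Ea = 56.0 kJ mol⁻¹)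
    racemization catalyst ⇌ dormant form (K = 3.00, k = 0.00780 min⁻¹, Ea = 96.0 kJ mol⁻¹, ΔH = −43.0 kJ mol⁻¹)
    (constants at 25 °C)

Moved singly from west, the halved precatalyst gives 22.4 %, the longer time 24.6 % and the cooling 18.5 %. Scaling my ratio by the difference between the activation energies of the two product steps gives 1.39 for dusk, an excess of 16.3 % against the 16.9 % it shows. The neighbouring flask, dusk kept at −25 °C, reckons the same way to 1.11, an excess of 5.34 %, and it gives 8.75 %, with left-handed product at 1.86 % and right-handed product at 1.56 %.

(The numbers in the tables stem from a simulated flask for substances that don't exist.)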